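**Plan**

- Numbering (target skeleton): C1 quaternary ring-fusion C–Me, C2, C3, C4 isopropyl carbinol, C5 ring-fusion CH, C6 CH–O-aroyl, C7, C8 =C(Me), C9 =CH, C10 CH–O-isovaleryl. The five-membered ring is C1–C5 and the seven-membered ring C1, C5–C10. The target is cis-fused, with C1–Me, H5, C4–OH and C10–O on one face and the isopropyl group and C6–O on the other.
- Retrosynthesis: cut the two acyl C–O bonds (O6–aroyl, O10–isovaleryl), then the C10–O, C6–O and C5–H bonds and the C8 methyl back to an ester. Last cut C7–C8 and C1–C10, which removes C8–C9–C10 as a vinylcarbene and leaves the diene C1=C5–C6=C7 of a 2-methyl-1-vinylcyclopentene.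
- Enabling feature: in the seven-membered ring the C8=C9 alkene lies between C7 and C10 and C1 is quaternary. The ring C1–C5–C6–C7–C8–C9–C10 is therefore the Cope product of a cis-divinylcyclopropane C6–C7–C8 built on that diene, whose five-membered ring (C1–C5 with the C4 carbinol) is ring-contracted terpinen-4-ol.
- Forward: the five-membered ring arises first (ozonolysis of silylated (R)-terpinen-4-ol, aldol condensation, methylenation). The seven-membered ring closes in the rhodium-carbene (4+3) step. Then C5/C6, C10 and the C8 methyl are set and the two esters attached.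
- Stereochemistry: C4 from the chiral pool; C1 from the chiral dirhodium catalyst through the boat Cope; C5 by silicon-tethered hydrogen delivery from O4; C6 by O4-directed anti reduction; C10 by convex-face epoxidation of the cis-fused bicycle.

Key step: step 6

Assumption: (R)-terpinen-4-ol is taken as purchasable in high enantiomeric purity; its carbinol carbon becomes C4 of the target unchanged.

**Route**

Step 1
Reactants: 1 (R)-terpinen-4-ol
Product: 2 (R)-terpinen-4-ol triethylsilyl ether
Conditions: Et3SiOTf, 2,6-lutidine, CH2Cl2, −78 to 0 °C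
Reagents that add atoms: triethylsilyl trifluoromethanesulfonate, CC[Si](CC)(CC)OS(=O)(=O)C(F)(F)F
Why: Silyl triflate silylation of a hindered tertiary alcohol with a non-nucleophilic base is routine and masks the hydroxyl (no carbene O–H insertion later, no retro-aldol after ring cleavage) without touching the C4 stereocentre.

Step 2
Reactants: 2 (R)-terpinen-4-ol triethylsilyl ether
Product: 4 (R)-6-oxo-3-(propan-2-yl)-3-(triethylsilyloxy)heptanal, via ozonide 3 (not isolated)
Conditions: O3, CH2Cl2, −78 °C; then PPh3, −78 to 23 °C
Reagents that add atoms: ozone, [O-][O+]=O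
Why: Ozonolysis with reductive work-up cleaves the only alkene to the methyl ketone and the aldehyde, while the quaternary silyloxy carbon is inert and keeps its configuration.

Step 3
Reactants: 4 (R)-6-oxo-3-(propan-2-yl)-3-(triethylsilyloxy)heptanal
Product: 6 (S)-2-methyl-5-(propan-2-yl)-5-(triethylsilyloxy)cyclopent-1-ene-1-carbaldehyde, via aldol adduct 5 (not isolated)
Conditions: piperidine, AcOH, toluene, 70 °C
Reagents that add atoms: none
Why: Amine–acid-catalysed intramolecular aldol condensation in the enamine mode makes the aldehyde α-carbon (C5) the nucleophile and the methyl ketone (C1) the electrophile, so the five-membered ring closes to the cyclopentenecarbaldehyde and not the acetylcyclopentene, with no new stereocentre.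

Step 4
Reactants: 6 (S)-2-methyl-5-(propan-2-yl)-5-(triethylsilyloxy)cyclopent-1-ene-1-carbaldehyde
Product: 7 (S)-1-ethenyl-2-methyl-5-(propan-2-yl)-5-(triethylsilyloxy)cyclopent-1-ene
Conditions: Ph3PCH3Br, KOt-Bu, THF, 0 to 23 °C
Reagents that add atoms: methyltriphenylphosphonium bromide, C[P+](c1ccccc1)(c1ccccc1)c1ccccc1.[Br-]
Why: Wittig methylenation of the enal gives the diene C1=C5–C6=C7 and leaves the tertiary silyl ether untouched.

Step 5
Reactants: 8 methyl but-3-enoate
Product: 9 methyl 2-diazobut-3-enoate
Conditions: 4-acetamidobenzenesulfonyl azide, DBU, MeCN, 0 °C; kept cold in pentane and used at once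
Reagents that add atoms: 4-acetamidobenzenesulfonyl azide, CC(=O)Nc1ccc(cc1)S(=O)(=O)N=[N+]=[N-]
Why: Regitz diazo transfer to the doubly activated methylene (allylic and α to the ester) is the standard entry to vinyldiazoacetates, which are used immediately because they slowly close to pyrazoles.

Step 6
Reactants: 7 (S)-1-ethenyl-2-methyl-5-(propan-2-yl)-5-(triethylsilyloxy)cyclopent-1-ene, 9 methyl 2-diazobut-3-enoate
Product: 11 C8-ester hydroazulene-5,8-diene (C1 methyl cis to C4 OSiEt3), via cis-divinylcyclopropane 10 (not isolated)
Conditions: Rh2(R-DOSP)4 (1 mol %), hexane, −40 to 23 °C, slow addition of 9 (2.5 equiv); then toluene, 110 °C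
Reagents that add atoms: none
Why: Rh2(R-DOSP)4 converts 9 into a divalent-rhodium vinylcarbene (donor vinyl, acceptor ester) whose carbene carbon C8 adds to the monosubstituted C6=C7 alkene of 7 (cyclopropanation, (2+1)), the usual preference of donor/acceptor carbenes placing the C8 vinyl group cis to the cyclopentenyl group on C6 and so giving the cis-divinylcyclopropane 10. On heating, 10 undergoes the divinylcyclopropane Cope rearrangement, a [3,3]-sigmatropic shift through the boat transition state that breaks C6–C8 and forms C1–C10; this is how the seven-membered ring closes, the overall result being a formal (4+3) cycloaddition with new skeletal bonds C7–C8 and C1–C10. The closest known reaction is the tandem asymmetric cyclopropanation/Cope rearrangement of vinyldiazoacetates with 2-methyl-1-vinylcycloalkenes under chiral dirhodium carboxylate catalysis. The one stereocentre that remains, quaternary C1, is set by the catalyst: its sense of induction on terminal alkenes (assigned by analogy to styrene cyclopropanation) fixes the configuration of C6 and C8 in 10, and the suprafacial boat Cope transfers it to C1 so that the C1 methyl ends up cis to the C4 silyloxy group. The step needs site selectivity (terminal vinyl group, not the tetrasubstituted C1=C5 alkene, and no O–H or Si–H bond for the carbene to insert into), which the substitution pattern and the silyl ether provide, and face selectivity at the vinyl group, which rests on the catalyst because the C4 centre is remote from C6=C7. The C1 methyl is the inward-pointing substituent in the boat, which is why the rearrangement is completed at 110 °C and not at the temperature of the cyclopropanation.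

Step 7
Reactants: 11 C8-ester hydroazulene-5,8-diene (C1 methyl cis to C4 OSiEt3)
Product: 12 C4 tertiary alcohol of the diene ester
Conditions: Bu4NF, THF, 0 to 23 °C
Reagents that add atoms: none
Why: Fluoride-induced cleavage of the triethylsilyl ether frees the C4 hydroxyl that anchors the next step, the ester and both alkenes being inert to fluoride.

Step 8
Reactants: 12 C4 tertiary alcohol of the diene ester
Product: 15 syn-4,6-diol (H5 cis to O4), via dimethylsilyl ether 13 (not isolated), via cyclic siloxane 14 (not isolated)
Conditions: (HMe2Si)2NH, 60 °C, then evaporation; Pt2(dvtms)3 (1 mol %; dvtms = 1,3-divinyltetramethyldisiloxane), toluene, 60 °C; then KF, KHCO3, 30% H2O2, THF/MeOH, 23 °C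
Reagents that add atoms: hydrogen peroxide, OO
Why: Tamao intramolecular hydrosilylation followed by Tamao–Fleming oxidation: the Si–H tethered to O4 adds across C5=C6 in the 5-endo sense under zerovalent-platinum catalysis, so hydrogen reaches C5 and silicon C6 on the face that carries O4 (H5 cis to O4 and to the C1 methyl, hence the cis ring fusion), and peroxide then replaces silicon by hydroxyl with retention.

Step 9
Reactants: 15 syn-4,6-diol (H5 cis to O4)
Product: 16 C6 ketone (4-hydroxy-6-oxo ester)
Conditions: Dess–Martin periodinane, NaHCO3, CH2Cl2, 0 to 23 °C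
Reagents that add atoms: none
Why: Dess–Martin oxidation converts the secondary C6 alcohol to the ketone under buffered near-neutral conditions that spare the tertiary alcohol and should neither epimerise C5 nor move the β,γ-alkene into conjugation.

Step 10
Reactants: 16 C6 ketone (4-hydroxy-6-oxo ester)
Product: 17 anti-4,6-diol (C6–OH trans to H5)
Conditions: Me4NBH(OAc)3, MeCN/AcOH, −30 to 0 °C
Reagents that add atoms: none
Why: Evans–Saksena hydroxyl-directed reduction: the C4 hydroxyl exchanges onto boron and hydride is delivered internally to the C6 carbonyl from the face of O4, which is also the open convex face of the now cis-fused bicycle, giving the 1,3-anti diol with the C6 hydroxyl on the concave face.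

Step 11
Reactants: 17 anti-4,6-diol (C6–OH trans to H5)
Product: 18 C6 triethylsilyl ether
Conditions: Et3SiCl, imidazole, DMAP (cat.), DMF, 23 °C
Reagents that add atoms: chlorotriethylsilane, CC[Si](Cl)(CC)CC
Why: Silyl chloride/imidazole silylation takes place only at the secondary C6 hydroxyl, the tertiary C4 hydroxyl being unreactive under these conditions, and blocks C6 during the work on C8–C10.

Step 12
Reactants: 18 C6 triethylsilyl ether
Product: 20 β,γ-unsaturated ester (C9=C10; mixture at C8), via dilithium dienolate 19 (not isolated)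
Conditions: LiN(i-Pr)2 (3 equiv), DMPU, THF, −78 °C; then AcOH, −78 °C
Reagents that add atoms: none
Why: Deconjugative protonation of an enoate: once the C4 alkoxide is formed the amide base removes the γ-hydrogen at C10 (the only position that gives an ester dienolate) and kinetic protonation at the α-carbon C8 gives the C9=C10 isomer, the C8 configuration being irrelevant because the next step erases it.

Step 13
Reactants: 20 β,γ-unsaturated ester (C9=C10; mixture at C8)
Product: 22 γ-hydroxy enoate (C10–OH cis to C1 methyl), via 9,10-epoxide 21 (not isolated)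
Conditions: mCPBA, NaHCO3, CH2Cl2, 0 °C; then DBU, 23 °C
Reagents that add atoms: 3-chloroperoxybenzoic acid, OOC(=O)c1cccc(Cl)c1
Why: Peracid (Prilezhaev) epoxidation of the only alkene followed by base-induced E1cB opening of the β,γ-epoxy ester: the peracid should approach the cis-fused bicycle on its convex face, which carries the C1 methyl, H5 and the hydrogen-bond-donating C4 hydroxyl, whereas the concave face is closed by the five-membered ring, its isopropyl group and the C6 silyloxy group, so oxygen is placed on C10 cis to the C1 methyl and DBU then returns the alkene to C8=C9.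

Step 14
Reactants: 22 γ-hydroxy enoate (C10–OH cis to C1 methyl)
Product: 23 allylic 1,4-diol (C8–CH2OH)
Conditions: i-Bu2AlH (5 equiv), CH2Cl2, −78 to −20 °C; aq. KNaC4H4O6
Reagents that add atoms: none
Why: Reduction of the conjugated methyl ester with i-Bu2AlH proceeds by 1,2-addition to the primary allylic alcohol, the silyl ether and the hydroxyls (as aluminium alkoxides) being unaffected.

Step 15
Reactants: 23 allylic 1,4-diol (C8–CH2OH)
Product: 25 C8-methyl 4,10-diol, via allylic mesylate 24 (not isolated)
Conditions: MsCl (1.05 equiv), Et3N, THF, −40 °C; then LiEt3BH, −40 to 0 °C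
Reagents that add atoms: none
Why: Selective sulfonylation of the unhindered primary allylic hydroxyl (the C10 hydroxyl is secondary and neopentylic, the C4 hydroxyl tertiary) followed by SN2 hydride displacement with LiEt3BH turns CH2OH into the C8 methyl group without allylic transposition.

Step 16
Reactants: 25 C8-methyl 4,10-diol, 26 isovaleryl chloride
Product: 27 C10 isovalerate
Conditions: pyridine, DMAP, CH2Cl2, 0 to 23 °C
Reagents that add atoms: none
Why: DMAP-catalysed acylation with the acid chloride esterifies the secondary allylic C10 hydroxyl with retention, the tertiary C4 hydroxyl being inert under these conditions.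

Step 17
Reactants: 27 C10 isovalerate
Product: 28 C6 alcohol
Conditions: HF·pyridine, pyridine, THF, 0 to 23 °C
Reagents that add atoms: none
Why: Buffered fluoride desilylation removes the secondary triethylsilyl ether without transesterifying or ionising the allylic isovalerate.

Step 18
Reactants: 29 4-hydroxybenzoic acid
Product: 31 4-(tert-butyldimethylsilyloxy)benzoic acid, via silyl ester 30 (not isolated)
Conditions: t-BuMe2SiCl (2.2 equiv), imidazole, DMF, 23 °C; then AcOH, THF, H2O, 23 °C
Reagents that add atoms: tert-butyldimethylsilyl chloride, CC(C)(C)[Si](C)(C)Cl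
Why: Exhaustive silylation followed by selective hydrolysis of the labile silyl ester leaves the aryl silyl ether and gives the phenol-protected acid, which prevents self-acylation in the coupling.

Step 19
Reactants: 28 C6 alcohol, 31 4-(tert-butyldimethylsilyloxy)benzoic acid
Product: 33 silyl-protected diester, via mixed anhydride 32 (not isolated)
Conditions: 2,4,6-Cl3C6H2COCl, Et3N, toluene, 23 °C; then 28, DMAP, 23 to 60 °C
Reagents that add atoms: none
Why: Yamaguchi esterification activates the acid as its mixed anhydride and DMAP transfers the aroyl group to the hindered secondary C6 hydroxyl with retention at C6, the tertiary C4 hydroxyl remaining free.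

Step 20
Reactants: 33 silyl-protected diester
Product: 34 target compound
Conditions: Bu4NF, AcOH, THF, 0 °C
Reagents that add atoms: none
Why: Fluoride desilylation cleaves the aryl silyl ether far faster than it attacks carboxylic esters, and buffering with acetic acid suppresses acyl migration and hydrolysis, so the phenol is released to give the target.

**Compound list**

1 | (R)-terpinen-4-ol, (R)-4-methyl-1-(propan-2-yl)cyclohex-3-en-1-ol | CC1=CC[C@@](O)(C(C)C)CC1 | starting material
2 | (R)-terpinen-4-ol triethylsilyl ether | CC1=CC[C@@](O[Si](CC)(CC)CC)(C(C)C)CC1 | intermediate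
3 | ozonide (1,2,4-trioxolane) of 2 | CC12CC[C@](O[Si](CC)(CC)CC)(C(C)C)CC(OO1)O2 | intermediate (not isolated)
4 | (R)-6-oxo-3-(propan-2-yl)-3-(triethylsilyloxy)heptanal | CC(=O)CC[C@](O[Si](CC)(CC)CC)(C(C)C)CC=O | intermediate
5 | aldol adduct, 2-hydroxy-2-methyl-5-(propan-2-yl)-5-(triethylsilyloxy)cyclopentane-1-carbaldehyde | CC1(O)CC[C@](O[Si](CC)(CC)CC)(C(C)C)C1C=O | intermediate (not isolated)
6 | (S)-2-methyl-5-(propan-2-yl)-5-(triethylsilyloxy)cyclopent-1-ene-1-carbaldehyde | CC1=C(C=O)[C@@](O[Si](CC)(CC)CC)(C(C)C)CC1 | intermediate
7 | (S)-1-ethenyl-2-methyl-5-(propan-2-yl)-5-(triethylsilyloxy)cyclopent-1-ene (diene C1=C5–C6=C7) | CC1=C(C=C)[C@@](O[Si](CC)(CC)CC)(C(C)C)CC1 | intermediate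
8 | methyl but-3-enoate | C=CCC(=O)OC | starting material
9 | methyl 2-diazobut-3-enoate | C=CC(=[N+]=[N-])C(=O)OC | intermediate
10 | cis-divinylcyclopropane (ring C6–C7–C8; C8 carries CO2Me and vinyl, C6 carries the cyclopentenyl group cis to the vinyl group) | COC(=O)[C@@]1(C=C)C[C@@H]1C2=C(C)CC[C@]2(O[Si](CC)(CC)CC)C(C)C | intermediate (not isolated)
11 | (4+3) adduct: bicyclo[5.3.0]deca-5,8-diene (skeleton numbering) with CO2Me on C8, methyl on C1, isopropyl and OSiEt3 on C4, methyl cis to OSiEt3 | COC(=O)C1=CC[C@]2(C)CC[C@](O[Si](CC)(CC)CC)(C(C)C)C2=CC1 | intermediate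
12 | C4 tertiary alcohol of 11 | COC(=O)C1=CC[C@]2(C)CC[C@](O)(C(C)C)C2=CC1 | intermediate
13 | C4 dimethylsilyl (Si–H) ether of 12 | COC(=O)C1=CC[C@]2(C)CC[C@](O[SiH](C)C)(C(C)C)C2=CC1 | intermediate (not isolated)
14 | cyclic siloxane O4–SiMe2–C6 (H5 and Si on the face of O4) | COC(=O)C1=CC[C@]2(C)CC[C@@]3(C(C)C)O[Si](C)(C)[C@@H](C1)[C@H]23 | intermediate (not isolated)
15 | syn-4,6-diol: C8 ester, C8=C9, cis ring fusion, C6–OH on the face of O4 and H5 | COC(=O)C1=CC[C@]2(C)CC[C@](O)(C(C)C)[C@@H]2[C@@H](O)C1 | intermediate
16 | C6 ketone (4-hydroxy-6-oxo ester) | COC(=O)C1=CC[C@]2(C)CC[C@](O)(C(C)C)[C@@H]2C(=O)C1 | intermediate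
17 | anti-4,6-diol: C6–OH trans to H5 and to O4 | COC(=O)C1=CC[C@]2(C)CC[C@](O)(C(C)C)[C@@H]2[C@H](O)C1 | intermediate
18 | C6 triethylsilyl ether of 17 | COC(=O)C1=CC[C@]2(C)CC[C@](O)(C(C)C)[C@@H]2[C@H](O[Si](CC)(CC)CC)C1 | intermediate
19 | dilithium salt: C4 alkoxide and ester dienolate (C8=C(OMe)O, C9=C10) | [Li+].[Li+].COC([O-])=C1C=C[C@]2(C)CC[C@]([O-])(C(C)C)[C@@H]2[C@H](O[Si](CC)(CC)CC)C1 | intermediate (not isolated)
20 | β,γ-unsaturated ester: C8–H(CO2Me), C9=C10, mixture at C8 | COC(=O)C1C=C[C@]2(C)CC[C@](O)(C(C)C)[C@@H]2[C@H](O[Si](CC)(CC)CC)C1 | intermediate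
21 | 9,10-epoxide of 20, oxygen on the face of the C1 methyl | COC(=O)C1[C@H]3O[C@H]3[C@]2(C)CC[C@](O)(C(C)C)[C@@H]2[C@H](O[Si](CC)(CC)CC)C1 | intermediate (not isolated)
22 | γ-hydroxy enoate: C8 ester, C8=C9, C10–OH cis to C1 methyl | COC(=O)C1=C[C@@H](O)[C@]2(C)CC[C@](O)(C(C)C)[C@@H]2[C@H](O[Si](CC)(CC)CC)C1 | intermediate
23 | allylic 1,4-diol: C8–CH2OH, C10–OH | OCC1=C[C@@H](O)[C@]2(C)CC[C@](O)(C(C)C)[C@@H]2[C@H](O[Si](CC)(CC)CC)C1 | intermediate
24 | primary allylic mesylate of 23 | CS(=O)(=O)OCC1=C[C@@H](O)[C@]2(C)CC[C@](O)(C(C)C)[C@@H]2[C@H](O[Si](CC)(CC)CC)C1 | intermediate (not isolated)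
25 | C8-methyl 4,10-diol with C6–OSiEt3 | CC1=C[C@@H](O)[C@]2(C)CC[C@](O)(C(C)C)[C@@H]2[C@H](O[Si](CC)(CC)CC)C1 | intermediate
26 | isovaleryl chloride (3-methylbutanoyl chloride) | CC(C)CC(=O)Cl | starting material
27 | C10 isovalerate with C6–OSiEt3 | CC1=C[C@@H](OC(=O)CC(C)C)[C@]2(C)CC[C@](O)(C(C)C)[C@@H]2[C@H](O[Si](CC)(CC)CC)C1 | intermediate
28 | C10 isovalerate with free C6–OH and C4–OH | CC1=C[C@@H](OC(=O)CC(C)C)[C@]2(C)CC[C@](O)(C(C)C)[C@@H]2[C@H](O)C1 | intermediate
29 | 4-hydroxybenzoic acid | O=C(O)c1ccc(O)cc1 | starting material
30 | tert-butyldimethylsilyl 4-(tert-butyldimethylsilyloxy)benzoate | CC(C)(C)[Si](C)(C)OC(=O)c1ccc(O[Si](C)(C)C(C)(C)C)cc1 | intermediate (not isolated)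
31 | 4-(tert-butyldimethylsilyloxy)benzoic acid | CC(C)(C)[Si](C)(C)Oc1ccc(C(=O)O)cc1 | intermediate
32 | mixed anhydride of 31 with 2,4,6-trichlorobenzoic acid | CC(C)(C)[Si](C)(C)Oc1ccc(C(=O)OC(=O)c2c(Cl)cc(Cl)cc2Cl)cc1 | intermediate (not isolated)
33 | C10 isovalerate, C6 4-(tert-butyldimethylsilyloxy)benzoate | CC1=C[C@@H](OC(=O)CC(C)C)[C@]2(C)CC[C@](O)(C(C)C)[C@@H]2[C@H](OC(=O)c2ccc(O[Si](C)(C)C(C)(C)C)cc2)C1 | intermediate
34 | CNP0086724.1: C10 isovalerate, C6 4-hydroxybenzoate, C4 tertiary alcohol | CC1=C[C@@H](OC(=O)CC(C)C)[C@]2(C)CC[C@](O)(C(C)C)[C@@H]2[C@H](OC(=O)c2ccc(O)cc2)C1 | target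

**Count and risks**

Total step count: 20. Longest linear sequence: 18 steps (steps 1–4, 6–17, 19, 20); steps 5 and 18 are side branches.

Steps most likely to fail:

1. Step 6. The unsubstituted vinyldiazoacetate may close to the pyrazole or dimerise faster than the carbene is captured by the hindered diene. The catalyst may not override the chiral diene in the cyclopropanation. The Cope rearrangement may stall because the C1 methyl points into the boat. Fallback, same bonds with a different carbene partner: starting from diene 7, the stable enol-silylated reagent methyl 2-diazo-3-(tert-butyldimethylsilyloxy)but-3-enoate F1 would be used. It is made from commercial methyl 2-diazo-3-oxobutanoate with t-BuMe2SiOTf and Et3N. The catalyst would be the adamantylglycinate complex, expected to be Rh2(R-PTAD)4, the combination with the strongest record for 2-methyl-1-vinylcycloalkenes. The same cyclopropanation/Cope sequence would give the C9 silyl enol ether adduct F2. Buffered fluoride (Bu4NF, AcOH, −20 °C) would unmask the β-keto ester F3 and NaBH4 (MeOH, 0 °C) would reduce it to the β-hydroxy ester F4. Mesylation (MsCl, Et3N) and DBU elimination would then give enoate 11, where the route is rejoined.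

2. Step 8. The 5-endo hydrosilylation may not take place at the hindered trisubstituted C5=C6 alkene, or platinum hydride may isomerise that alkene into conjugation with the enoate before silicon is delivered. Fallback, oxygen first and hydrogen by a 1,2-shift: starting from silyl ether 11, mCPBA (NaHCO3, CH2Cl2, 0 °C) should epoxidise the electron-rich C5=C6 alkene on the face away from the C1 methyl and the C4 silyloxy group, giving the 5,6-epoxide F5. A Meinwald rearrangement (BF3·OEt2, CH2Cl2, −78 °C) would move the C6 hydrogen to C5 anti to the departing oxygen, placing H5 cis to O4, and give the silyloxy ketone F6. Bu4NF would then free the C4 hydroxyl and the route is rejoined at 16.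

3. Step 13 (with step 12). Facial selectivity of the epoxidation may be poor or inverted, the peracid entering anti to the angular methyl on the concave face; γ-deprotonation at the neopentylic C10 in step 12 may also be incomplete. Fallback, inverting the sense of the operation so that the same facial bias gives the wanted epimer: starting from 18, γ-selective allylic oxidation with Rh2(cap)4 (dirhodium tetracaprolactamate) and t-BuOOH (CH2Cl2, 23 °C) would give the C10 enone F7. Luche reduction (NaBH4, CeCl3·7H2O, MeOH, −78 °C) would then add hydride on the face the peracid preferred, leaving the hydroxyl cis to the C1 methyl, and the route is rejoined at 22.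

**Further compounds**

F1 | step 6 | methyl 2-diazo-3-(tert-butyldimethylsilyloxy)but-3-enoate | C=C(O[Si](C)(C)C(C)(C)C)C(=[N+]=[N-])C(=O)OC
F2 | step 6 | C9 silyl enol ether adduct (as 11 with OSi(t-Bu)Me2 on C9) | COC(=O)C1=C(O[Si](C)(C)C(C)(C)C)C[C@]2(C)CC[C@](O[Si](CC)(CC)CC)(C(C)C)C2=CC1
F3 | step 6 | β-keto ester (C9 ketone, C8–H ester, mixture at C8) | COC(=O)C1C(=O)C[C@]2(C)CC[C@](O[Si](CC)(CC)CC)(C(C)C)C2=CC1
F4 | step 6 | β-hydroxy ester (C9–OH, mixture at C8 and C9) | COC(=O)C1C(O)C[C@]2(C)CC[C@](O[Si](CC)(CC)CC)(C(C)C)C2=CC1
F5 | step 8 | 5,6-epoxide of 11, oxygen trans to C1 methyl and O4 | COC(=O)C1=CC[C@]2(C)CC[C@](O[Si](CC)(CC)CC)(C(C)C)[C@]23O[C@@H]3C1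
F6 | step 8 | C6 ketone with C4–OSiEt3, H5 cis to O4 | COC(=O)C1=CC[C@]2(C)CC[C@](O[Si](CC)(CC)CC)(C(C)C)[C@@H]2C(=O)C1
F7 | step 13 | C10 enone (γ-oxo enoate) with C6–OSiEt3 | COC(=O)C1=CC(=O)[C@]2(C)CC[C@](O)(C(C)C)[C@@H]2[C@H](O[Si](CC)(CC)CC)C1
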